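The route builds benzoate ring D onto a finished, oxygen-differentiated ring A instead of joining two arenes. In ring D the oxygen on D4 lies para to the ester carbon D1 and next to D3, the carbon bonded to C6 of ring A. This pattern is the imprint of a 1-methoxy-3-silyloxybutadiene carrying ring A on C2 and methyl propiolate. One thermal [4+2] cycloaddition forms D1–D2 and D5–D6, and loss of methanol aromatises the adduct without oxidant, leaving D4 as the only silyl-masked oxygen. The precursor, (E)-diene 11 with a 4-benzyloxy-2,6-bis(methoxymethoxy)phenyl group, comes from a Negishi coupling and an enol silylation. The benzyl-masked oxygen later becomes O1 of the flavone.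

Key step: step 6

Labels: ring A is C4a/C5–C8/C8a of the chromenone, ring C is the pyranone, and ring B is the 4-hydroxyphenyl group on C2. Ring D is the benzoate on C6, with D1 the ester-bearing carbon, D3 the carbon bonded to C6 and D4 the methoxy-bearing carbon.
Assumption: the target holds no stereocentre and its SMILES fixes no sense for the C6–D3 axis, so hindered biaryl intermediates are carried as racemic or freely rotating material.

Step 1
Reactants: 1 phloroglucinol (benzene-1,3,5-triol)
Product: 2 5-(benzyloxy)benzene-1,3-diol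
Conditions: 1 (3 equiv), BnBr (1 equiv), K2CO3 (1 equiv), DMF, rt
Reagents that add atoms: benzyl bromide, BrCc1ccccc1
Why: Williamson etherification in a dipolar aprotic solvent favours O- over C-benzylation, and the excess of the cheap, water-soluble triol holds back double alkylation and is washed out on work-up.

Step 2
Reactants: 2 5-(benzyloxy)benzene-1,3-diol
Product: 3 1-(benzyloxy)-3,5-bis(methoxymethoxy)benzene
Conditions: MOMCl (2.6 equiv), i-Pr2NEt (3 equiv), CH2Cl2, 0 °C to rt
Reagents that add atoms: chloromethyl methyl ether, COCCl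
Why: Standard acetal protection of phenols (O-alkylation with MOMCl and a hindered amine base) caps both remaining hydroxyls and installs the two chelating directing groups used in step 4.

Step 3
Reactants: 4 (E)-4-methoxybut-3-en-2-one
Product: 6 (Z)-3-iodo-4-methoxybut-3-en-2-one, via acetoxy iodide adduct 5 (not isolated)
Conditions: NIS, AcOH, CH2Cl2, rt, dark; then Et3N, rt
Reagents that add atoms: N-iodosuccinimide, O=C1CCC(=O)N1I
Why: Electrophilic iodo-acetoxylation of the push-pull enol ether followed by base-induced elimination of acetic acid, the protocol established for β-methoxyacrylates, should give the α-iodo enone as the more stable (Z) isomer with methoxy anti to acetyl.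

Step 4
Reactants: 3 1-(benzyloxy)-3,5-bis(methoxymethoxy)benzene; 6 (Z)-3-iodo-4-methoxybut-3-en-2-one
Product: 9 (E)-3-[4-(benzyloxy)-2,6-bis(methoxymethoxy)phenyl]-4-methoxybut-3-en-2-one, via aryllithium 7 (not isolated), via arylzinc chloride 8 (not isolated)
Conditions: 3, n-BuLi, THF, 0 °C; ZnCl2, 0 °C to rt; 6, Pd2(dba)3 (2 mol %), SPhos (8 mol %), THF, 50 °C
Reagents that add atoms: none
Why: Cooperative directed ortho-metalation between the two chelating acetal oxygens, lithium-to-zinc exchange and a Negishi coupling of the α-iodo enone (a known partner class for organozincs) with a bulky biarylphosphine suited to doubly ortho-substituted nucleophiles make the aryl–vinyl bond with retention, so methoxy stays anti to acetyl and only the descriptor changes from (Z) to (E).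

Step 5
Reactants: 9 (E)-3-[4-(benzyloxy)-2,6-bis(methoxymethoxy)phenyl]-4-methoxybut-3-en-2-one
Product: 11 (E)-2-[4-(benzyloxy)-2,6-bis(methoxymethoxy)phenyl]-1-methoxy-3-(tert-butyldimethylsilyloxy)buta-1,3-diene, via potassium enolate 10 (not isolated)
Conditions: KN(SiMe3)2, THF, −78 °C; TBSCl, −78 °C to rt
Reagents that add atoms: tert-butyldimethylsilyl chloride, CC(C)(C)[Si](C)(C)Cl
Why: The acetyl CH3 is the only enolisable position, so deprotonation with a hindered potassium amide and O-silylation of the cross-conjugated enolate (silyl enol ether formation) gives the diene without exposing the acetals to a Lewis acidic silyl triflate.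

Step 6
Reactants: 11 (E)-2-[4-(benzyloxy)-2,6-bis(methoxymethoxy)phenyl]-1-methoxy-3-(tert-butyldimethylsilyloxy)buta-1,3-diene; 12 methyl propiolate
Product: 14 methyl 3-[4-(benzyloxy)-2,6-bis(methoxymethoxy)phenyl]-4-(tert-butyldimethylsilyloxy)benzoate, via cyclohexadiene adduct 13 (not isolated)
Conditions: 12 (4 equiv), 4 Å MS, BHT (cat.), PhMe, 110 °C, sealed tube; concentrate; Et3N, CH2Cl2, rt
Reagents that add atoms: none
Why: The silyloxy group on C3 and the methoxy group on C1 of 11 both raise the HOMO coefficient at the terminal CH2, which attacks the unsubstituted β-carbon of 12 (D5–D6) while the methoxy-bearing CH closes onto the ester-bearing carbon (D1–D2) in an asynchronous concerted, normal-electron-demand Diels–Alder reaction. The closest known reaction type is the benzannulation of 1-methoxy-3-silyloxybutadienes, 2-alkyl congeners included, with propiolates to give 4-oxygenated benzoates. Ring D closes in the intermolecular [4+2] mode, both sigma bonds forming on one face of the s-cis diene, to give 1,4-cyclohexadiene 13. In 13 the doubly allylic CH2 is γ to the ester, so heat or triethylamine triggers a vinylogous E1cB 1,4-loss of methanol and ring D aromatises without oxidant, which erases the single sp3 C–OMe centre of racemic 13 and leaves no stereocentre. The step needs regioselectivity (oxygen para and not meta to the ester), and the matched push of the two oxygen donors secures it, because the aryl group on C2 is twisted out of conjugation by its ortho acetals and is electronically almost silent. The (E) geometry keeps methoxy on the outside of the s-cis diene, the slim linear dienophile is the partner best able to pass the ortho acetals, and the sieves take up methanol so that unreacted silyl enol ether is not solvolysed.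

Step 7
Reactants: 14 methyl 3-[4-(benzyloxy)-2,6-bis(methoxymethoxy)phenyl]-4-(tert-butyldimethylsilyloxy)benzoate
Product: 16 methyl 3-[4-(benzyloxy)-2,6-bis(methoxymethoxy)phenyl]-4-methoxybenzoate, via caesium phenoxide 15 (not isolated)
Conditions: CsF, MeI, DMF, rt
Reagents that add atoms: iodomethane, CI
Why: Fluoride-induced desilylation releases the ester-stabilised phenoxide, which is trapped in the same flask by SN2 methylation (one-pot exchange of an aryl silyl ether for an aryl alkyl ether), while the benzyl ether, the acetals and the ester are inert.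

Step 8
Reactants: 16 methyl 3-[4-(benzyloxy)-2,6-bis(methoxymethoxy)phenyl]-4-methoxybenzoate
Product: 17 methyl 3-[4-hydroxy-2,6-bis(methoxymethoxy)phenyl]-4-methoxybenzoate
Conditions: H2 (1 atm), Pd/C (10 wt %), EtOAc, rt
Reagents that add atoms: none
Why: Catalytic hydrogenolysis of the benzyl aryl ether frees only the oxygen para to the biaryl bond, since acetals, ester and methyl ether are untouched and no reducible C=C bond is present at this stage.

Step 9
Reactants: 17 methyl 3-[4-hydroxy-2,6-bis(methoxymethoxy)phenyl]-4-methoxybenzoate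
Product: 18 methyl 3-[4-hydroxy-3-iodo-2,6-bis(methoxymethoxy)phenyl]-4-methoxybenzoate
Conditions: NIS (1.0 equiv), CH2Cl2, −20 to 0 °C, dark
Reagents that add atoms: N-iodosuccinimide, O=C1CCC(=O)N1I
Why: In this electrophilic aromatic iodination the two free ring A positions are constitutionally equivalent and each is activated by three oxygens, whereas ring D is deactivated by its ester, so one equivalent of NIS at low temperature should stop at the mono-iodide ortho to the phenol.

Step 10
Reactants: 19 4-ethynylphenol
Product: 20 1-ethynyl-4-(methoxymethoxy)benzene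
Conditions: MOMCl, i-Pr2NEt, CH2Cl2, 0 °C to rt
Reagents that add atoms: chloromethyl methyl ether, COCCl
Why: Acetal protection of the phenol keeps it from competing as a nucleophile for the acylpalladium species in step 11 and uses the same group as ring A, so that one final operation removes all three.

Step 11
Reactants: 18 methyl 3-[4-hydroxy-3-iodo-2,6-bis(methoxymethoxy)phenyl]-4-methoxybenzoate; 20 1-ethynyl-4-(methoxymethoxy)benzene
Product: 22 methyl 3-{5,7-bis(methoxymethoxy)-2-[4-(methoxymethoxy)phenyl]-4-oxo-4H-chromen-6-yl}-4-methoxybenzoate, via ynone 21 (not isolated)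
Conditions: 20 (1.5 equiv), PdCl2(dppf) (5 mol %), CO (20 bar), Et2NH, 120 °C, autoclave
Reagents that add atoms: carbon monoxide, [C-]#[O+]
Why: Carbonylative Sonogashira coupling (oxidative addition of zerovalent palladium to the C–I bond, CO insertion, alkynylation) gives ynone 21, whose ortho phenol closes ring C by 6-endo-dig oxa-Michael addition in the secondary-amine medium known to favour flavones over aurones, while high CO pressure suppresses direct coupling.

Step 12
Reactants: 22 methyl 3-{5,7-bis(methoxymethoxy)-2-[4-(methoxymethoxy)phenyl]-4-oxo-4H-chromen-6-yl}-4-methoxybenzoate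
Product: 23 methyl 3-[5,7-dihydroxy-2-(4-hydroxyphenyl)-4-oxo-4H-chromen-6-yl]-4-methoxybenzoate (CNP0261185.0)
Conditions: HCl (1.25 M in MeOH), 50 °C
Reagents that add atoms: none
Why: Acid-catalysed transacetalisation to methanol cleaves all three methoxymethyl ethers, the methyl ester being degenerate toward methanolysis and the aryl methyl ether inert.

Compound list
1 | phloroglucinol | Oc1cc(O)cc(O)c1 | starting material
2 | 5-(benzyloxy)benzene-1,3-diol | Oc1cc(O)cc(OCc2ccccc2)c1 | intermediate
3 | 1-(benzyloxy)-3,5-bis(methoxymethoxy)benzene | COCOc1cc(OCOC)cc(OCc2ccccc2)c1 | intermediate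
4 | (E)-4-methoxybut-3-en-2-one | CO/C=C/C(C)=O | starting material
5 | 2-iodo-1-methoxy-3-oxobutyl acetate (diastereomer mixture, not isolated) | COC(OC(C)=O)C(I)C(C)=O | intermediate
6 | (Z)-3-iodo-4-methoxybut-3-en-2-one | CO/C=C(\I)C(C)=O | intermediate
7 | [4-(benzyloxy)-2,6-bis(methoxymethoxy)phenyl]lithium (not isolated) | [Li]c1c(OCOC)cc(OCc2ccccc2)cc1OCOC | intermediate
8 | [4-(benzyloxy)-2,6-bis(methoxymethoxy)phenyl]zinc chloride (not isolated) | Cl[Zn]c1c(OCOC)cc(OCc2ccccc2)cc1OCOC | intermediate
9 | (E)-3-[4-(benzyloxy)-2,6-bis(methoxymethoxy)phenyl]-4-methoxybut-3-en-2-one | CO/C=C(/C(C)=O)c1c(OCOC)cc(OCc2ccccc2)cc1OCOC | intermediate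
10 | potassium enolate of 9 (not isolated) | CO/C=C(/C(=C)[O-])c1c(OCOC)cc(OCc2ccccc2)cc1OCOC.[K+] | intermediate
11 | (E)-2-[4-(benzyloxy)-2,6-bis(methoxymethoxy)phenyl]-1-methoxy-3-(tert-butyldimethylsilyloxy)buta-1,3-diene | CO/C=C(/C(=C)O[Si](C)(C)C(C)(C)C)c1c(OCOC)cc(OCc2ccccc2)cc1OCOC | intermediate
12 | methyl propiolate | C#CC(=O)OC | starting material
13 | methyl 5-[4-(benzyloxy)-2,6-bis(methoxymethoxy)phenyl]-4-(tert-butyldimethylsilyloxy)-6-methoxycyclohexa-1,4-diene-1-carboxylate (racemic, not isolated) | COC(=O)C1=CCC(O[Si](C)(C)C(C)(C)C)=C(c2c(OCOC)cc(OCc3ccccc3)cc2OCOC)C1OC | intermediate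
14 | methyl 3-[4-(benzyloxy)-2,6-bis(methoxymethoxy)phenyl]-4-(tert-butyldimethylsilyloxy)benzoate | COC(=O)c1ccc(O[Si](C)(C)C(C)(C)C)c(-c2c(OCOC)cc(OCc3ccccc3)cc2OCOC)c1 | intermediate
15 | caesium 2-[4-(benzyloxy)-2,6-bis(methoxymethoxy)phenyl]-4-(methoxycarbonyl)phenoxide (not isolated) | COC(=O)c1ccc([O-])c(-c2c(OCOC)cc(OCc3ccccc3)cc2OCOC)c1.[Cs+] | intermediate
16 | methyl 3-[4-(benzyloxy)-2,6-bis(methoxymethoxy)phenyl]-4-methoxybenzoate | COC(=O)c1ccc(OC)c(-c2c(OCOC)cc(OCc3ccccc3)cc2OCOC)c1 | intermediate
17 | methyl 3-[4-hydroxy-2,6-bis(methoxymethoxy)phenyl]-4-methoxybenzoate | COC(=O)c1ccc(OC)c(-c2c(OCOC)cc(O)cc2OCOC)c1 | intermediate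
18 | methyl 3-[4-hydroxy-3-iodo-2,6-bis(methoxymethoxy)phenyl]-4-methoxybenzoate | COC(=O)c1ccc(OC)c(-c2c(OCOC)cc(O)c(I)c2OCOC)c1 | intermediate
19 | 4-ethynylphenol | C#Cc1ccc(O)cc1 | starting material
20 | 1-ethynyl-4-(methoxymethoxy)benzene | C#Cc1ccc(OCOC)cc1 | intermediate
21 | methyl 3-[4-hydroxy-2,6-bis(methoxymethoxy)-3-{3-[4-(methoxymethoxy)phenyl]prop-2-ynoyl}phenyl]-4-methoxybenzoate (not isolated) | COC(=O)c1ccc(OC)c(-c2c(OCOC)cc(O)c(C(=O)C#Cc3ccc(OCOC)cc3)c2OCOC)c1 | intermediate
22 | methyl 3-{5,7-bis(methoxymethoxy)-2-[4-(methoxymethoxy)phenyl]-4-oxo-4H-chromen-6-yl}-4-methoxybenzoate | COC(=O)c1ccc(OC)c(-c2c(OCOC)cc3oc(-c4ccc(OCOC)cc4)cc(=O)c3c2OCOC)c1 | intermediate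
23 | methyl 3-[5,7-dihydroxy-2-(4-hydroxyphenyl)-4-oxo-4H-chromen-6-yl]-4-methoxybenzoate | COC(=O)c1ccc(OC)c(-c2c(O)cc3oc(-c4ccc(O)cc4)cc(=O)c3c2O)c1 | target

Total step count: 12.
Longest linear sequence: 10 steps from phloroglucinol (steps 1, 2, 4, 5, 6, 7, 8, 9, 11, 12). Steps 3 and 10 are one-step side branches.

Steps most likely to fail

Step 6. The 2,3-disubstituted diene may reach the planar s-cis arrangement only with difficulty, and the ortho acetals shield both of its faces. Cycloaddition could then be outrun by protodesilylation of the silyl enol ether and by oligomerisation of the propiolate. The fallback gives up the cycloaddition and makes the C6–D3 bond directly by cross-coupling. It sets out from 3, which is metalated as in step 4 through 7 to arylzinc chloride 8. This is joined with purchased methyl 3-iodo-4-methoxybenzoate F1 in a Negishi biaryl coupling (Pd2(dba)3, SPhos, THF, 60 °C). That coupling gives 16, where the route is rejoined.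

Step 4. Transmetalation and reductive elimination at the doubly ortho-substituted arylzinc may be slow. Protodezincation and reductive deiodination of the vinyl iodide could then consume both partners before coupling. The fallback builds the side chain by classical carbonyl chemistry, sets out from 3 and comes back at 9.
- Aryllithium 7 is quenched with allyl bromide (CuI cat., THF) to give 2-allyl-5-(benzyloxy)-1,3-bis(methoxymethoxy)benzene F2.
- Tsuji–Wacker oxidation (PdCl2, CuCl, O2, DMF–H2O) gives 1-[4-(benzyloxy)-2,6-bis(methoxymethoxy)phenyl]propan-2-one F3.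
- Crossed Claisen formylation at the benzylic CH2 (NaH, ethyl formate, THF; AcOH quench) gives 2-[4-(benzyloxy)-2,6-bis(methoxymethoxy)phenyl]-3-oxobutanal F4, which is largely enolised.
- O-methylation with dimethyl sulfate and K2CO3 in DMF, the sequence used for β-methoxyacrylates, gives 9.

Step 11. Oxidative addition at the iodide flanked by two oxygen substituents may be slow. Diethylamine may intercept the acylpalladium species (aminocarbonylation), non-carbonylative coupling may lead to benzofuran closure, and the ynone may close 5-exo instead of 6-endo. The fallback avoids both the iodide and carbon monoxide, sets out from phenol 17 and rejoins at 22.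
- Magnesium-mediated ortho-formylation (Casnati–Skattebøl reaction: MgCl2, Et3N, paraformaldehyde, MeCN, reflux) should give methyl 3-[3-formyl-4-hydroxy-2,6-bis(methoxymethoxy)phenyl]-4-methoxybenzoate F5.
- Alkyne 20 is converted with EtMgBr into {[4-(methoxymethoxy)phenyl]ethynyl}magnesium bromide F6.
- Two equivalents of F6 are used on F5 (THF, 0 °C). The first deprotonates the phenol, and the ester is inert to alkynyl Grignard reagents at this temperature. The product is racemic methyl 3-[4-hydroxy-3-{1-hydroxy-3-[4-(methoxymethoxy)phenyl]prop-2-yn-1-yl}-2,6-bis(methoxymethoxy)phenyl]-4-methoxybenzoate F7.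
- MnO2 in CH2Cl2 oxidises this alcohol to ynone 21, which is isolated here, and warming 21 with Et2NH in EtOH closes ring C to 22.

Further compounds
F1 | step 6 | methyl 3-iodo-4-methoxybenzoate (purchased) | COC(=O)c1ccc(OC)c(I)c1
F2 | step 4 | 2-allyl-5-(benzyloxy)-1,3-bis(methoxymethoxy)benzene | C=CCc1c(OCOC)cc(OCc2ccccc2)cc1OCOC
F3 | step 4 | 1-[4-(benzyloxy)-2,6-bis(methoxymethoxy)phenyl]propan-2-one | CC(=O)Cc1c(OCOC)cc(OCc2ccccc2)cc1OCOC
F4 | step 4 | 2-[4-(benzyloxy)-2,6-bis(methoxymethoxy)phenyl]-3-oxobutanal (drawn as the keto-aldehyde tautomer, racemic) | CC(=O)C(C=O)c1c(OCOC)cc(OCc2ccccc2)cc1OCOC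
F5 | step 11 | methyl 3-[3-formyl-4-hydroxy-2,6-bis(methoxymethoxy)phenyl]-4-methoxybenzoate | COC(=O)c1ccc(OC)c(-c2c(OCOC)cc(O)c(C=O)c2OCOC)c1
F6 | step 11 | {[4-(methoxymethoxy)phenyl]ethynyl}magnesium bromide | Br[Mg]C#Cc1ccc(OCOC)cc1
F7 | step 11 | methyl 3-[4-hydroxy-3-{1-hydroxy-3-[4-(methoxymethoxy)phenyl]prop-2-yn-1-yl}-2,6-bis(methoxymethoxy)phenyl]-4-methoxybenzoate (racemic) | COC(=O)c1ccc(OC)c(-c2c(OCOC)cc(O)c(C(O)C#Cc3ccc(OCOC)cc3)c2OCOC)c1
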